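The readings are calculated for substances that don't exist, noise included.

A small charge of substrate in this flask becomes open intermediate, part of which goes on to target with the partner, and the next run must settle whether the charges stay and when to stop.

common to all: substrate 5.0 × 10⁻⁴ M

| charge | partner | capture agent | remark | time |
|---|---|---|---|---|
| blue | 1.2 equiv | 0.50 mM | the very flask that is asked about, followed so far |  |
| flask | 1.20 equiv | 0.500 mM |  | 10 min |

blue run (percent of the substrate charged)

| time / min | open intermediate / % | target / % |
|---|---|---|
| 0.333 | 46.6 | 7.9 |
| 0.500 | 56.7 | 12.8 |
| 0.833 | 65.1 | 21.7 |
| 1.33 | 65.0 | 28.4 |
| 2.50 | 62.7 | 36.0 |
| 4.00 | 58.5 | 36.6 |

(readings scatter by 1 percentage point)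

1. time, not beyond 10 min, at which the flask holds most open intermediate
2. the amount of open intermediate, in percent of the substrate charged, at that time
3. the first time at which open intermediate reaches 33%, in the same percent, in min

- the numbers in the tables scatter by 1 percentage point (one standard deviation)

Target reads 36.0% at 2.50 min and 36.6% at 4.00 min, equal within the scatter, while open intermediate still reads 58.5%. The reckoning made here follows one molecule of partner and supposes two exits for it: into target with open intermediate, or into capture agent, with chances in the ratio of those two amounts times a constant. Supposing that the partner charge has passed through one of the two exits by 4.00 min, taking open intermediate at a constant mean, and writing amounts as fractions of the substrate charged: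

capture agent left = capture charge − partner charge + target = 16.6%

target / ln(capture charge / capture agent left) = 0.204

This is the fork yield, the target gained for each unit fall in the logarithm of capture agent; it is the usual selectivity factor times the mean open intermediate. By this rule, with the partner charge and that mean held, a larger capture charge lowers target. The next run leaves the charges as they are and stops at 1.08 min, midway between two open intermediate readings that agree within the scatter, 65.1% and 65.0%.

The forecast puts the peak at 1.05 min, slightly before that midpoint, with 66% and the asked crossing at 0.19 min, and reads the stall as a sign that “the conversion is dying or being inhibited”.

The flask gives a peak of 65.5% at 1.17 min and the crossing at 0.190 min.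

    open intermediate + second intermediate → target (k = 36.0 /M/s)
    partner → second intermediate (k = 0.960 /s)
    2 open intermediate → homo product (k = 0.400 /M/s)
    second intermediate + capture agent → trapped intermediate (k = 75.0 /M/s)
    substrate → open intermediate (k = 0.0400 /s)

Partner reaches the fork as second intermediate, and at 10.0 min the flask keeps 19% of its capture agent, against the reckoned 16.6%. The neighbour flask holds 2.60 equiv of capture agent, all else as charged. The same fork yield, with open intermediate taken as in the first flask, gives for that neighbour in two passes:

target = fork yield × ln(capture charge / (capture charge − partner charge)) = 12.6%

target = fork yield × ln(capture charge / (capture charge − partner charge + target)) = 10.9%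

That neighbour peaks at 87.4%, above the first flask, and holds 9.13% of target at 10.0 min.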